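Its constants are those of an exercise.

If the enzyme in this flask dies before the substrate is used up, the answer lies in how much work its whole life holds.

substrate 0.011 M; enzyme 0.084 mol%; added ligand 10 µM; time 1.5 h

    substrate + enzyme → product + enzyme, rate k1*[substrate]*[enzyme]/(1 + ([substrate]/Km1) + ([product]/Kp1)) (Km1 = 18.9 mM, Kp1 = 9.66 mM, k1 = 74900 /M/min)
    enzyme → spent catalyst (k2 = 0.194 /min)
    enzyme + added ligand ⇌ idle complex (K3 = 1.3 × 10⁵ /M, k3 = 2.15 × 10⁵ /M/min)

* part of the substrate gone at 1.5 h
* the product standing at 1.5 h, as a percentage of the substrate charged

Two chemists dispute this flask, and they share one integral. Each substrate lost gives one product, so the product in the rate law of step 1 can be written as charge minus substrate left, and the rate separates: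

k1 × (area under free enzyme against time) = a × ln(charge / substrate left) − b × conversion,

with a = 1 + charge/Kp = 2.14 and b = charge/Kp − charge/Km = 0.557.

They differ over the area. The first chemist notes that the equilibrium constant of step 3 times the added ligand is 1.3, so he counts the working enzyme as the charge divided by 2.30, dying at k2 all the same. That gives an area of his working enzyme over k2, a right side of 1.55, and, by repeated substitution, a conversion of 58.4%.

I hold otherwise. Step 2 takes free enzyme and not idle complex, so k2 times the area equals all the enzyme lost, parked or not. With the parking counted, the enzyme's life is about 11.9 min, shorter than the 90 min of the run, so nearly the whole charge is lost. The quantity to carry is therefore the lifetime dose, k1 times the enzyme charged divided by k2, here 3.57. Conversion stands on both sides, so I put 1 into the small term, solve the logarithm and repeat, which gives 85.5%, then 84.9%, then 84.9%. Product equals substrate lost.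

The forecast gives 85% (82% to 88%) for both answers, holding that “the ligand only parks it reversibly”.

The simulation gives 84.9% of the substrate gone and 84.9% as product, which matches my reckoning and not the first chemist's. His division comes near as a split of the catalyst still alive, not of the catalyst charged: in the flask at 1.50 h, idle complex over enzyme reads 1.37 against his 1.3. The neighbour with 0.034 mol% of enzyme has a dose of 1.44, and its simulated 56.0% put into the integral returns 1.44. In the flask at 1.50 h, enzyme stands at 0.0199% and idle complex at 0.0272%, so the dose unspent is 0.00168, worth 0.012 percentage points of conversion. At 15.0 h the conversion reads 84.9%.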